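I have no rate constants for these flasks, so I start from a ratio that needs none.

| setting | north | south-east | dusk | spring | midnight | dawn |
|---|---|---|---|---|---|---|
| substrate | 3.4 × 10⁻⁴ M | 0.0025 M | 2.5 × 10⁻⁴ M | 5.0 × 10⁻⁴ M | 0.0010 M | 0.0020 M |
| partner | 1 mM | 1 mM | 1.00 mM | 1.00 mM | 1.00 mM | 1.00 mM |
| capture agent | 0.15 mM | 0.15 mM | 0.150 mM | 0.150 mM | 0.150 mM | 0.150 mM |
| remark | run made earlier | run made earlier |  |  |  |  |
| time |  |  | 2.5 min | 2.5 min | 2.5 min | 2.5 min |

| run | time / s | double product / % |
|---|---|---|
| north | 12.0 | 14 |
| north | 40.0 | 19 |
| north | 60.0 | 16 |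
| north | 120 | 9 |
| south-east | 12.0 | 1 |
| south-east | 40.0 | 3 |
| south-east | 60.0 | 4 |
| south-east | 120 | 3 |

(each reading ± 1.5 percentage points)

- "hardly changes" means that all values lie within two and a half points (for a concentration: within two and a half percent of the largest)

- [double product] at the end for dusk, spring, midnight, dawn, in this order
- the shape of the row from first to last (hardly changes / rises all the way / falls all the way / rises, then falls / falls, then rises)

Each addition of partner to substrate puts one more partner on the same molecule. So I define the partner load r, the mean number of partners available per substrate charged, as c(partner) divided by c(substrate). For midnight, the load is 1.00.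

I read the table by load. The north run has 2.94. Its double product reads 19% at 40.0 s but 9% at 120 s, so something takes it away. The south-east run has 0.400. Its late readings are 4% and 3%, each with a scatter of 1.5 percentage points.

As a first guess, I let the steps run at similar speed and reckon the spread of molecules from its mean. A Poisson distribution around r then gives the share holding two partners: r squared, divided by two, times exp(−r). For the south-east run, that share is 5.36%. The mean of its late readings is 3.50%, a factor of 0.653. I do not yet know what takes the difference, and the factor is rough, but I carry it over unchanged.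

Multiplying by c(substrate), I reckon 2.39 × 10⁻⁵ M for dusk, 8.83 × 10⁻⁵ M for spring, 1.20 × 10⁻⁴ M for midnight and 9.90 × 10⁻⁵ M for dawn. In my reckoning, midnight stands highest.

The forecast gives 1.500 × 10⁻⁵ M, 3.500 × 10⁻⁵ M, 8.000 × 10⁻⁵ M and 7.000 × 10⁻⁵ M, a row that rises, then falls: “I expect a rise, then a slight fall, though the fall is uncertain.”

The flask gives 6.01 × 10⁻⁶ M, 8.82 × 10⁻⁵ M, 1.17 × 10⁻⁴ M and 7.32 × 10⁻⁵ M, a row that rises, then falls.

    substrate + partner → single product (k = 150 M⁻¹ s⁻¹)
    partner + single product → double product (k = 80.0 M⁻¹ s⁻¹)
    partner + double product → triple product (k = 74.0 M⁻¹ s⁻¹)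
    partner + triple product → tetra adduct (k = 7.40 M⁻¹ s⁻¹)
    double product ⇌ isomer of the product (K = 0.470, k = 0.0240 s⁻¹)
    single product + capture agent → trapped intermediate (k = 320 M⁻¹ s⁻¹)

Midnight ends with 0% of its partner free and 25.8% of its substrate unchanged. I count the partners held in each form, with the trapped intermediate holding one and the isomer of the product two. Midnight then holds 1.00 per substrate charged, against a load of 1.00. In dawn, partner is the limiting reagent, with 0% left, and the load is 0.500. The same count gives 0.500.

All runs were computed for an exercise; scatter was added.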